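**Fade constant.** Per minute, target in the autumn run fell by a share of 0.0187 min⁻¹ between its last two readings, and we call this pseudo-first-order loss the fade constant. The dawn run reads 0.0192 min⁻¹ over the same times. We want to know when to stop the flask below.

common to all: catalyst 0.05 mol%
- autumn: starting material 0.50 M; reagent 2 equiv; second substrate 2.8 equiv; run made earlier
- dawn: starting material 0.50 M; reagent 2 equiv; second substrate 4.4 equiv; run made earlier
- dusk: starting material 0.25 M; reagent 2 equiv; second substrate 2 equiv; run made earlier
- flask: starting material 0.50 M; reagent 2.00 equiv; second substrate 2.00 equiv; time 50 min

| autumn: time / min | autumn: target / % | dawn: time / min | dawn: target / % | dusk: time / min | dusk: target / % |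
|---|---|---|---|---|---|
| 3.00 | 14 | 3.00 | 12 | 3.00 | 2 |
| 8.00 | 25 | 8.00 | 18 | 8.00 | 12 |
| 20.0 | 21 | 20.0 | 16 | 20.0 | 19 |
| 50.0 | 12 | 50.0 | 9 | 50.0 | 19 |

(scatter of a reading: 1.5 percentage points)

- the best time, 50 min at the latest, for target
- the amount of target, in percent of the starting material charged, at that time
- earliest time at which at least nineteen twentieths of that best amount are there, in min
- latest time at which they still are, in min

**Peak time.** If target follows exp(−fade·time) − exp(−rise·time), setting the slope to zero puts the peak at ln(rise/fade)/(rise − fade). Running the fade back from autumn's 20.0 min reading gives a ceiling of 30.5%, and its first reading then gives a rise constant of 0.240 min⁻¹.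

**What matters.** With these two constants the peak of the curve stands at 11.5 min. A fade constant of 0.0374 min⁻¹ moves it to 9.18 min, while a rise constant of 0.120 min⁻¹ moves it to 18.4 min. For these two changes, the time on this curve therefore moves more with the rise. We commit to 11.5 min for the flask and to no height, keeping autumn's rise although the flask holds less second substrate.

**The forecast.** It expects 29% at 12 min, with the window from 8 min to 18 min, and argues that “More second substrate lowers the peak”.

**The flask.** It gives 27.0% at 12.8 min, and the window runs from 8.36 min to 19.4 min, so there are 11.0 min in which to stop.

    starting material + reagent + catalyst → catalyst + target (k = 313 M⁻² min⁻¹)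
    second substrate + reagent + catalyst → catalyst + second product (k = 440 M⁻² min⁻¹)
    target + catalyst ⇌ isomer of the product + catalyst, rate k3*[catalyst]*[target] forward; the back reaction follows from the equilibrium constant (K = 2.70, k = 233 M⁻¹ min⁻¹)

**The fall.** Carried from 12.8 min to the end at the fade constant 0.0187 min⁻¹, the flask's best comes to 13.5%. The flask holds 18.1% of target at that end, with target still made at 0.463 of the rate at which it is used, each step taken net. The neighbour flask with 0.85 M of starting material reaches a best of 31.9% and ends at 15.9%, above the 12.5% that the fade constant gives even over the full 50 min. The largest single effect on the flask's height is the turning of target into isomer of the product, both ways: without it, the highest target goes from 27.0% to 56.3%.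

The numbers in the tables stem from a simulated flask with constants of no real substance, noise included.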